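## Structural features

The target is a stilbene trimer made of two 2,3-diaryl-2,3-dihydrobenzofurans. The ring A unit (O1, C2, C3, C3a–C7a) carries a 4-hydroxyphenyl group at C2, a hydroxyl at C4 and an (E)-4-hydroxystyryl group at C6. Its C3 is bonded to C6' of the ring B unit, which carries a 3,4-dihydroxyphenyl group at C2', a 3,5-dihydroxyphenyl group at C3' and a hydroxyl at C4'. There are four stereocentres in two adjacent pairs, C2/C3 (R,R) and C2'/C3' (S,S), each trans on its furan ring; aromatic ring B insulates the pairs, so one cannot direct the other. Rings A and B are both resorcinols whose carbon substituent (C3, C3') sits on the carbon between the two oxygens (C3a, C3a'), with a second carbon substituent para to it (styryl at C6, C3 at C6'). Electrophilic substitution of a 5-substituted resorcinol goes to the other positions, and this is the real difficulty. Fragile features are the E-stilbene (light, acid, oxidants, hydrogenation), eight phenols including a catechol, and the benzylic C2–O and C2'–O bonds, which ionise in acid because their aryl groups are para-oxygenated. That lability is also useful: C2 and C2' can be set trans by closure under control of C3 and C3', so only C3 and C3' need absolute control. The key step uses the ring A pattern directly: C3a lies between the oxygen-bearing C4 and C7a and para to C6, which is what results when an ynol ether supplies C3a and C7a and a 3-substituted cyclobutenone supplies C4, C5, C6 and C7.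

## Logic of the disconnections

34 to 33: the seven O–CH3 bonds are cut. Free phenols, above all the catechol, would not survive carbenoid, organolithium and ketene chemistry, and methyl is the one ether without a reactive benzylic C–H bond. There is no skeletal gain; the demand is a single Lewis acid step that spares the stilbene and both benzylic C–O bonds.

33 to 32: O1–C2 is cut. C2 is benzylic to a para-methoxyphenyl group, so it ionises easily and closes trans to the substituent on C3, and either ring A oxygen gives the same ring. One ring and one stereocentre drop out. The forward step needs an acid mild enough for the stilbene and fast closure so that C3 does not lose its proton.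

32 to 31: two Si–O bonds are cut (protecting groups only). The forward step must free the aryl oxygen and may free the carbinol oxygen.

31 to 20 and 26 (key): C3a–C4 and C7–C7a are cut, which takes ring A apart into a two-carbon alkyne unit (C3a, C7a) and a four-carbon ketene unit (C4–C7). The cut is made here because the inter-oxygen substitution pattern is exactly the one this annulation delivers. The gain is the loss of a whole aromatic ring and a convergent split. The forward step must be thermal and neutral, with regiochemistry fixed by the alkyne polarisation and C3 left untouched.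

26 to 22 and 23, then 22 to 21: the bond between the cyclobutenone C3 and the styryl carbon is cut, then C–Br is exchanged for C–CO2H. This gives two small commercial pieces. The demand is retention of the E geometry through halodecarboxylation and lithiation.

20 to 17: the oxygen-bearing alkyne carbon (future C7a) is removed as a one-carbon unit, leaving an ester whose carbonyl carbon is the future C3a. The ester is the function a carbenoid insertion delivers. The demand is that strongly basic reagents do not epimerise C3 or eliminate the β-silyloxy group.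

17 to 14 and 16, then 16 to 15: C3–C2 is cut. A catalyst-controlled C–H insertion makes C3 in one step and splits off the 4-methoxybenzyl unit. The configuration at C2 need not be controlled. The demand is facial control by the catalyst alone and preference for the benzylic methylene over the methoxy groups.

14 to 13 to 12: the diazo group is removed, then C6'–CH2 is cut. C6' is meta to both ring B oxygens and cannot be functionalised late, so a bromide is carried from the start. The forward steps are a cross-coupling and a diazo transfer that leave C2' and C3' alone.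

12 to 11 to 9 (through 10): C2' is first inverted (the ring A logic again: thermodynamic trans under control of C3'), then C2'–C3' is cut. An intramolecular carbene C–H insertion closes the furan ring and needs a chiral catalyst for C3' only. The carbene, flanked by two ortho alkoxy groups, must choose the benzylic methylene.

9 to 8 to 7 to 4 and 5 (through 6): functional group changes, then the C3'–aryl bond is cut. The inter-oxygen carbon substituent of ring B is the formyl carbon of the starting arene, so the 1,2,3,5 pattern is bought and not made. The demand is tolerance of the aryl bromide by the Grignard reagent.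

4 to 2 and 3, then 2 to 1: two aryl C–O bonds are cut. Both fluorides are activated by the ortho formyl group. The demand is clean monosubstitution in the first step.

## Other disconnections considered

Alternative 1: The cut is C3'–C3a' of ring B, formed by a 1,2-shift during oxidative ring contraction of flavanone A1 to ester A2 with PhI(OAc)2 (trivalent iodine), H2SO4 and trimethyl orthoformate.
- In its favour: A1 comes from cheap aldol chemistry, the contraction gives the trans ring directly, and the C6' bromide is already in place.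
- Against it here: A2 has a methoxycarbonyl group at C3' where the target has the 3,5-dimethoxyphenyl ring. Replacing it (for example by decarboxylative arylation through a benzylic radical) adds steps and relays C3' from C2' instead of setting it directly. The absolute configuration rests on enantiopure A1, which can racemise by ring opening to the chalcone in acid. The electron-rich veratryl ring may also compete for the oxidant.
- Comparison: on the bromide handle it is the equal of 12. On relative configuration it is better than steps 6 and 7, which make the cis ring and then epimerise it. It also needs no chiral rhodium catalyst, which is better on cost. Overall it is longer once the aryl group is installed, and it does nothing for ring A, so it could only replace steps 1 to 7.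

Alternative 2: The cuts are O1–C2 and O1'–C2' together. Oxidation of the open bis(4-hydroxybenzyl) compound A3 with Ag2O or DDQ would give two para-quinone methides, to which the ortho hydroxyls of rings A and B add, giving A4.
- In its favour: both furan rings close in one operation, which is better step economy than the separate closures at steps 7 and 17. A4 carries four methyl ethers where 33 carries seven, so the last deprotection is easier; that is also better. No silyl groups are needed.
- Against it here: A3 must already hold C3 and C3' as isolated diarylmethine stereocentres and must already have the C3–C3a bond at the inter-oxygen carbon of ring A, so the central problem is only moved. The oxidant must choose two 4-alkylphenols in the presence of two free resorcinols and an electron-rich stilbene. The products again carry 4-hydroxyphenyl groups at C2 and C2' and can be oxidised further.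
- Comparison: mechanistically both plans set C2 and C2' trans under control of C3 and C3', so they are equal on that point. The chosen plan builds ring A and the C3–C3a bond in the same step, which this alternative leaves unsolved.

Alternative 3: The cuts are C3a'–C7a', C4'–C5' and C6'–C7', so ring B and its furan ring are assembled by a [2+2+2] reaction. Cp*RuCl(cod) (divalent ruthenium) would join the ynol ether and alkynylboronate ends of diyne A5 and then insert the terminal alkyne A6, giving boronate A7.
- In its favour: it is the most convergent of all, better than the chosen plan on that point. The substitution pattern of ring B is fixed by the tether and the boron, and all four stereocentres are present before the coupling.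
- Against it here: A6 already contains the complete ring A unit, so the inter-oxygen pattern of ring A still needs its own solution. A5 is an alkynyl ether of a secondary benzylic alcohol with two adjacent stereocentres, a thermally labile and hard-to-make class. The propargylic centres of A5 and A6 are prone to isomerisation to allenes. The terminal alkyne must insert in one orientation to place C3 at C6' and not C5'. A7 still needs C–B oxidation.
- Comparison: equal or better on convergence and on the number of steps after the coupling; clearly worse on the accessibility and stability of the partners. The chosen key step needs no metal and only thermally robust partners.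

Key step: step 15

## Route

Numbering: benzofuran numbering, unprimed for the ring A unit and primed for the ring B unit. ArB = (2S,3S)-2-(3,4-dimethoxyphenyl)-3-(3,5-dimethoxyphenyl)-4-methoxy-2,3-dihydro-1-benzofuran-6-yl. SC = (1R,2S)-2-[(tert-butyldimethylsilyl)oxy]-1-ArB-2-(4-methoxyphenyl)ethyl.

Assumption: Rh2(S-PTAD)4 (step 6) and Rh2(R-PTTL)4 (step 11) are taken to induce the configurations drawn; if either induces the opposite sense, its mirror-image catalyst is used and nothing else changes.

Remark: the carbinol carbon that becomes C2 is carried as the syn (S) epimer, which is the one the insertion of step 11 should deliver. It is re-formed in step 17, and from the syn epimer both ionisation–closure and direct displacement with inversion lead to the trans ring.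

Step 1
Reactants: 1 4-bromo-2,6-difluorobenzaldehyde
Product: 2 4-bromo-2-fluoro-6-methoxybenzaldehyde
Conditions: NaOMe (1.0 equiv), MeOH, 0 °C → rt
Reagents that add atoms: sodium methoxide, C[O-].[Na+]
Why: Nucleophilic aromatic substitution (SNAr) of a fluoride ortho to the formyl group; the methoxy group introduced deactivates the ring, so the second fluoride should survive one equivalent, and bromide is a much poorer leaving group in this manifold.

Step 2
Reactants: 2 4-bromo-2-fluoro-6-methoxybenzaldehyde; 3 (3,4-dimethoxyphenyl)methanol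
Product: 4 4-bromo-2-[(3,4-dimethoxyphenyl)methoxy]-6-methoxybenzaldehyde
Conditions: NaH, THF, 0 → 50 °C
Reagents that add atoms: none
Why: Second SNAr, by the sodium alkoxide of 3 at the remaining fluorine, which is still activated by the ortho formyl group; this installs the benzylic ether whose methylene becomes C2'.

Step 3
Reactants: 4 4-bromo-2-[(3,4-dimethoxyphenyl)methoxy]-6-methoxybenzaldehyde; 5 1-bromo-3,5-dimethoxybenzene
Product: 7 rac-{4-bromo-2-[(3,4-dimethoxyphenyl)methoxy]-6-methoxyphenyl}(3,5-dimethoxyphenyl)methanol, via arylmagnesium bromide 6 (not isolated)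
Conditions: Mg, THF (5 → 6); then 4, THF, 0 °C; aq. NH4Cl
Reagents that add atoms: none
Why: Grignard addition to an aldehyde; the aryl bromide of 4 does not exchange with an arylmagnesium halide at 0 °C, and the carbinol centre is removed by oxidation in the next step.

Step 4
Reactants: 7 rac-{4-bromo-2-[(3,4-dimethoxyphenyl)methoxy]-6-methoxyphenyl}(3,5-dimethoxyphenyl)methanol
Product: 8 {4-bromo-2-[(3,4-dimethoxyphenyl)methoxy]-6-methoxyphenyl}(3,5-dimethoxyphenyl)methanone
Conditions: Dess–Martin periodinane, CH2Cl2, rt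
Reagents that add atoms: none
Why: Dess–Martin oxidation of a diaryl carbinol to the benzophenone under neutral conditions that leave the benzyl ether, the bromide and the electron-rich rings alone.

Step 5
Reactants: 8 {4-bromo-2-[(3,4-dimethoxyphenyl)methoxy]-6-methoxyphenyl}(3,5-dimethoxyphenyl)methanone
Product: 9 {[4-bromo-2-[(3,4-dimethoxyphenyl)methoxy]-6-methoxyphenyl](3,5-dimethoxyphenyl)methylidene}hydrazine (E/Z mixture)
Conditions: N2H4·H2O (excess), AcOH (cat.), n-BuOH, 110 °C
Reagents that add atoms: hydrazine, NN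
Why: Condensation of a ketone with hydrazine to the N-unsubstituted hydrazone; the carbonyl is flanked by two ortho alkoxy groups, hence the excess reagent, acid catalysis and heat.

Step 6
Reactants: 9 {[4-bromo-2-[(3,4-dimethoxyphenyl)methoxy]-6-methoxyphenyl](3,5-dimethoxyphenyl)methylidene}hydrazine
Product: 11 (2R,3S)-6-bromo-2-(3,4-dimethoxyphenyl)-3-(3,5-dimethoxyphenyl)-4-methoxy-2,3-dihydro-1-benzofuran (cis), via diaryldiazomethane 10 (not isolated)
Conditions: MnO2, CH2Cl2, 0 °C, filtration; Rh2(S-PTAD)4 (1 mol %), CH2Cl2, 0 °C → rt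
Reagents that add atoms: none
Why: Dehydrogenation of the hydrazone gives diazo compound 10, whose dirhodium donor/donor carbene undergoes intramolecular 1,5 C–H insertion into the benzylic ether methylene, forming C3'–C2' and the furan ring; the chiral carboxylate ligands select one enantiotopic hydrogen and so set C3' as S, and the insertion geometry gives the cis ring. The oxygen-activated benzylic methylene should outcompete the methoxy C–H bonds.

Step 7
Reactants: 11 (2R,3S)-6-bromo-2-(3,4-dimethoxyphenyl)-3-(3,5-dimethoxyphenyl)-4-methoxy-2,3-dihydro-1-benzofuran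
Product: 12 (2S,3S)-6-bromo-2-(3,4-dimethoxyphenyl)-3-(3,5-dimethoxyphenyl)-4-methoxy-2,3-dihydro-1-benzofuran (trans; ArB–Br)
Conditions: CF3CO2H, CH2Cl2, 0 °C → rt
Reagents that add atoms: none
Why: Acid-mediated epimerisation: protonation of the ring oxygen lets C2'–O ionise to the 3,4-dimethoxybenzylic cation, which recloses on the phenol oxygen to the more stable trans isomer; C3' is not involved, so its S configuration dictates 2'S.

Step 8
Reactants: 12 (2S,3S)-6-bromo-2-(3,4-dimethoxyphenyl)-3-(3,5-dimethoxyphenyl)-4-methoxy-2,3-dihydro-1-benzofuran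
Product: 13 methyl 2-ArB-acetate
Conditions: BrZnCH2CO2Me (from BrCH2CO2Me, Zn, THF), Pd2(dba)3 (cat.), XPhos (cat.), THF, 60 °C
Reagents that add atoms: methyl bromoacetate, COC(=O)CBr
Why: Negishi-type coupling of an aryl bromide with a Reformatsky reagent (palladium-catalysed α-arylation of an acetate); both positions ortho to the bromide are unsubstituted and the neutral zinc enolate leaves the dihydrobenzofuran alone.

Step 9
Reactants: 13 methyl 2-ArB-acetate
Product: 14 methyl 2-diazo-2-ArB-acetate
Conditions: p-ABSA, DBU, MeCN, 0 °C → rt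
Reagents that add atoms: 4-acetamidobenzenesulfonyl azide, CC(=O)Nc1ccc(cc1)S(=O)(=O)N=[N+]=[N-]
Why: Regitz diazo transfer to an arylacetate enolate; C2' and C3' carry no acidic hydrogen under these conditions and are untouched.

Step 10
Reactants: 15 (4-methoxyphenyl)methanol
Product: 16 tert-butyl[(4-methoxyphenyl)methoxy]dimethylsilane
Conditions: TBSCl, imidazole, CH2Cl2, rt
Reagents that add atoms: tert-butyldimethylsilyl chloride, CC(C)(C)[Si](C)(C)Cl
Why: Imidazole-promoted silylation of a primary alcohol; the silyl ether activates the benzylic C–H bonds electronically and is bulky enough to steer the insertion that follows.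

Step 11
Reactants: 14 methyl 2-diazo-2-ArB-acetate; 16 tert-butyl[(4-methoxyphenyl)methoxy]dimethylsilane
Product: 17 methyl (2S,3S)-3-[(tert-butyldimethylsilyl)oxy]-2-ArB-3-(4-methoxyphenyl)propanoate
Conditions: Rh2(R-PTTL)4 (1 mol %), 16 (4 equiv), PhCF3, rt, slow addition of 14
Reagents that add atoms: none
Why: Intermolecular C–H insertion of a donor/acceptor dirhodium carbenoid into the benzylic C–H bond α to the silyloxy group, the bond best able to stabilise positive charge; the chiral carboxylate ligands control the carbenoid face and set the carbon that becomes C3 (2S here), with the syn carbinol following from the preferred approach of the methylene. Excess 16 and slow addition hold back carbene dimerisation and attack at methoxy groups.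

Step 12
Reactants: 17 methyl (2S,3S)-3-[(tert-butyldimethylsilyl)oxy]-2-ArB-3-(4-methoxyphenyl)propanoate
Product: 20 tert-butyl{[(1S,2R)-2-ArB-1-(4-methoxyphenyl)-4-{[tri(propan-2-yl)silyl]oxy}but-3-yn-1-yl]oxy}dimethylsilane, via dibromoenolate 18 (not isolated), via lithium ynolate 19 (not isolated)
Conditions: CH2Br2, lithium 2,2,6,6-tetramethylpiperidide, THF, −78 °C; 17; LiN(SiMe3)2, −78 → −20 °C; n-BuLi, −78 → 0 °C; TIPSOTf, −78 °C → rt
Reagents that add atoms: dibromomethane, BrCBr; triisopropylsilyl trifluoromethanesulfonate, CC(C)[Si](C(C)C)(C(C)C)OS(=O)(=O)C(F)(F)F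
Why: Kowalski ester homologation stopped at the ynolate: (dibromomethyl)lithium adds to the ester carbonyl, the amide base holds the dibromomethyl ketone as enolate 18, bromine–lithium exchange gives a carbenoid whose 1,2-shift (retention at the migrating carbon) yields ynolate 19, and the silyl triflate silylates on oxygen. The ester meets only a reagent that is more nucleophile than base, at −78 °C, which should spare the C3–H and the β-silyloxy group.

Step 13
Reactants: 21 (E)-3-(4-methoxyphenyl)prop-2-enoic acid
Product: 22 1-[(E)-2-bromoethenyl]-4-methoxybenzene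
Conditions: NBS, LiOAc (cat.), MeCN–H2O, rt
Reagents that add atoms: N-bromosuccinimide, O=C1CCC(=O)N1Br
Why: Catalytic Hunsdiecker-type bromodecarboxylation of an electron-rich cinnamic acid: electrophilic bromination of the alkene followed by decarboxylative elimination gives the E vinyl bromide.

Step 14
Reactants: 22 1-[(E)-2-bromoethenyl]-4-methoxybenzene; 23 3-ethoxycyclobut-2-en-1-one
Product: 26 3-[(E)-2-(4-methoxyphenyl)ethenyl]cyclobut-2-en-1-one, via styryllithium 24 (not isolated), via lithium cyclobutenolate 25 (not isolated)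
Conditions: t-BuLi (2 equiv), Et2O, −78 °C; 23, −78 °C; aq. HCl, 0 °C
Reagents that add atoms: water, O
Why: Bromine–lithium exchange with retention of the E geometry, 1,2-addition to the vinylogous ester carbonyl, then acid hydrolysis of the enol ether and loss of water; this is the standard entry to 3-substituted cyclobutenones.

Step 15
Reactants: 20 tert-butyl{[(1S,2R)-2-ArB-1-(4-methoxyphenyl)-4-{[tri(propan-2-yl)silyl]oxy}but-3-yn-1-yl]oxy}dimethylsilane; 26 3-[(E)-2-(4-methoxyphenyl)ethenyl]cyclobut-2-en-1-one
Product: 31 2-SC-5-[(E)-2-(4-methoxyphenyl)ethenyl]-3-{[tri(propan-2-yl)silyl]oxy}phenol, via vinylketene 27 (not isolated), via cyclobutenone adduct 28 (not isolated), via dienylketene 29 (not isolated), via cyclohexadienone 30 (not isolated)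
Conditions: toluene (0.2 M), 26 (1.5 equiv), 80 → 110 °C, argon, dark
Reagents that add atoms: none
Why: Danheiser benzannulation of a cyclobutenone with a siloxyalkyne, the known route to resorcinol monosilyl ethers. On heating, 26 opens by 4π electrocyclic ring opening to vinylketene 27, whose electrophilic ketene carbon is attacked by the alkyne carbon remote from oxygen, so the [2+2] cycloaddition gives 28 with the side chain next to the carbonyl (new bond C3a–C4) and the siloxy carbon bonded to the former C2 of 26 (new bond C7a–C7). Adduct 28 opens (4π) to dienylketene 29, which closes ring A by thermal 6π electrocyclisation to 30 and tautomerises to phenol 31. The required selectivity is this regiochemistry, and it is secured by the polarisation of the ynol ether, which puts the side chain between the two oxygens and the styryl group para to it. No stereocentre is formed; C3 is a spectator next to the alkyne and, with no acid, base or metal present, should keep its R configuration, as should C2' and C3'. Chemoselectivity rests on the ynol ether being by far the most electron-rich π bond, so the styryl alkene and the arenes should not compete for the ketene, and silyl and methyl ethers are inert to heat alone. Excess 26 offsets ketene dimerisation, and exclusion of air and light protects the E alkene.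

Step 16
Reactants: 31 2-SC-5-[(E)-2-(4-methoxyphenyl)ethenyl]-3-{[tri(propan-2-yl)silyl]oxy}phenol
Product: 32 2-[(1R,2S)-1-ArB-2-hydroxy-2-(4-methoxyphenyl)ethyl]-5-[(E)-2-(4-methoxyphenyl)ethenyl]benzene-1,3-diol
Conditions: Bu4NF (3 equiv), THF, 0 °C → rt; AcOH
Reagents that add atoms: none
Why: Fluoride cleavage of the aryl triisopropylsilyl ether and the benzylic tert-butyldimethylsilyl ether; methyl ethers, stilbene and ring B are inert. Incomplete cleavage of the benzylic silyl ether would not matter, since the next step ionises that position in any case.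

Step 17
Reactants: 32 2-[(1R,2S)-1-ArB-2-hydroxy-2-(4-methoxyphenyl)ethyl]-5-[(E)-2-(4-methoxyphenyl)ethenyl]benzene-1,3-diol
Product: 33 (2R,3R)-3-ArB-2-(4-methoxyphenyl)-6-[(E)-2-(4-methoxyphenyl)ethenyl]-2,3-dihydro-1-benzofuran-4-ol
Conditions: p-TsOH·H2O (cat.), CH2Cl2, 0 °C
Reagents that add atoms: none
Why: Acid-catalysed cyclodehydration: the para-methoxybenzylic alcohol ionises and either of the two equivalent flanking phenol oxygens captures the cation in a 5-exo closure anti to the ArB group on C3, giving the trans ring (2R from 3R). Because the carbinol is syn, displacement with inversion would give the same isomer.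

Step 18
Reactants: 33 (2R,3R)-3-ArB-2-(4-methoxyphenyl)-6-[(E)-2-(4-methoxyphenyl)ethenyl]-2,3-dihydro-1-benzofuran-4-ol
Product: 34 4-[(2S,3S)-3-(3,5-dihydroxyphenyl)-4-hydroxy-6-[(2R,3R)-4-hydroxy-2-(4-hydroxyphenyl)-6-[(E)-2-(4-hydroxyphenyl)ethenyl]-2,3-dihydro-1-benzofuran-3-yl]-2,3-dihydro-1-benzofuran-2-yl]benzene-1,2-diol (target)
Conditions: BBr3 (excess), CH2Cl2, −78 °C → rt; MeOH, then H2O
Reagents that add atoms: none
Why: Lewis acid cleavage of all seven aryl methyl ethers (borate formation, bromide attack on methyl), the usual last step for stilbene oligomers. Both furan rings are the thermodynamic trans isomers, so reversible ionisation at C2 or C2' should return the same configuration.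

## Compound list

1 | 4-bromo-2,6-difluorobenzaldehyde | O=Cc1c(F)cc(Br)cc1F | starting material
2 | 4-bromo-2-fluoro-6-methoxybenzaldehyde | COc1cc(Br)cc(F)c1C=O | intermediate
3 | (3,4-dimethoxyphenyl)methanol | COc1ccc(CO)cc1OC | starting material
4 | 4-bromo-2-[(3,4-dimethoxyphenyl)methoxy]-6-methoxybenzaldehyde | COc1cc(Br)cc(OCc2ccc(OC)c(OC)c2)c1C=O | intermediate
5 | 1-bromo-3,5-dimethoxybenzene | COc1cc(Br)cc(OC)c1 | starting material
6 | (3,5-dimethoxyphenyl)magnesium bromide | COc1cc([Mg]Br)cc(OC)c1 | intermediate (not isolated)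
7 | rac-{4-bromo-2-[(3,4-dimethoxyphenyl)methoxy]-6-methoxyphenyl}(3,5-dimethoxyphenyl)methanol | COc1cc(Br)cc(OCc2ccc(OC)c(OC)c2)c1C(O)c1cc(OC)cc(OC)c1 | intermediate
8 | {4-bromo-2-[(3,4-dimethoxyphenyl)methoxy]-6-methoxyphenyl}(3,5-dimethoxyphenyl)methanone | COc1cc(Br)cc(OCc2ccc(OC)c(OC)c2)c1C(=O)c1cc(OC)cc(OC)c1 | intermediate
9 | hydrazone of 8 (E/Z mixture) | COc1cc(Br)cc(OCc2ccc(OC)c(OC)c2)c1C(=NN)c1cc(OC)cc(OC)c1 | intermediate
10 | 5-bromo-2-[diazo(3,5-dimethoxyphenyl)methyl]-1-[(3,4-dimethoxyphenyl)methoxy]-3-methoxybenzene | COc1cc(Br)cc(OCc2ccc(OC)c(OC)c2)c1C(=[N+]=[N-])c1cc(OC)cc(OC)c1 | intermediate (not isolated)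
11 | (2R,3S)-6-bromo-2-(3,4-dimethoxyphenyl)-3-(3,5-dimethoxyphenyl)-4-methoxy-2,3-dihydro-1-benzofuran (cis) | Brc1cc(OC)c2c(c1)O[C@@H](c1ccc(OC)c(OC)c1)[C@H]2c1cc(OC)cc(OC)c1 | intermediate
12 | (2S,3S)-6-bromo-2-(3,4-dimethoxyphenyl)-3-(3,5-dimethoxyphenyl)-4-methoxy-2,3-dihydro-1-benzofuran (trans) | Brc1cc(OC)c2c(c1)O[C@H](c1ccc(OC)c(OC)c1)[C@H]2c1cc(OC)cc(OC)c1 | intermediate
13 | methyl 2-ArB-acetate | COC(=O)Cc1cc(OC)c2c(c1)O[C@H](c1ccc(OC)c(OC)c1)[C@H]2c1cc(OC)cc(OC)c1 | intermediate
14 | methyl 2-diazo-2-ArB-acetate | COC(=O)C(=[N+]=[N-])c1cc(OC)c2c(c1)O[C@H](c1ccc(OC)c(OC)c1)[C@H]2c1cc(OC)cc(OC)c1 | intermediate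
15 | (4-methoxyphenyl)methanol | COc1ccc(CO)cc1 | starting material
16 | tert-butyl[(4-methoxyphenyl)methoxy]dimethylsilane | COc1ccc(CO[Si](C)(C)C(C)(C)C)cc1 | intermediate
17 | methyl (2S,3S)-3-[(tert-butyldimethylsilyl)oxy]-2-ArB-3-(4-methoxyphenyl)propanoate | COC(=O)[C@H]([C@H](O[Si](C)(C)C(C)(C)C)c1ccc(OC)cc1)c1cc(OC)c2c(c1)O[C@H](c1ccc(OC)c(OC)c1)[C@H]2c1cc(OC)cc(OC)c1 | intermediate
18 | lithium (3S,4S)-1,1-dibromo-4-[(tert-butyldimethylsilyl)oxy]-3-ArB-4-(4-methoxyphenyl)but-1-en-2-olate | [Li]OC(=C(Br)Br)[C@H]([C@H](O[Si](C)(C)C(C)(C)C)c1ccc(OC)cc1)c1cc(OC)c2c(c1)O[C@H](c1ccc(OC)c(OC)c1)[C@H]2c1cc(OC)cc(OC)c1 | intermediate (not isolated)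
19 | lithium (3R,4S)-4-[(tert-butyldimethylsilyl)oxy]-3-ArB-4-(4-methoxyphenyl)but-1-yn-1-olate | [Li]OC#C[C@H]([C@H](O[Si](C)(C)C(C)(C)C)c1ccc(OC)cc1)c1cc(OC)c2c(c1)O[C@H](c1ccc(OC)c(OC)c1)[C@H]2c1cc(OC)cc(OC)c1 | intermediate (not isolated)
20 | tert-butyl{[(1S,2R)-2-ArB-1-(4-methoxyphenyl)-4-{[tri(propan-2-yl)silyl]oxy}but-3-yn-1-yl]oxy}dimethylsilane | CC(C)[Si](C(C)C)(C(C)C)OC#C[C@H]([C@H](O[Si](C)(C)C(C)(C)C)c1ccc(OC)cc1)c1cc(OC)c2c(c1)O[C@H](c1ccc(OC)c(OC)c1)[C@H]2c1cc(OC)cc(OC)c1 | intermediate
21 | (E)-3-(4-methoxyphenyl)prop-2-enoic acid | COc1ccc(/C=C/C(=O)O)cc1 | starting material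
22 | 1-[(E)-2-bromoethenyl]-4-methoxybenzene | COc1ccc(/C=C/Br)cc1 | intermediate
23 | 3-ethoxycyclobut-2-en-1-one | CCOC1=CC(=O)C1 | starting material
24 | [(E)-2-(4-methoxyphenyl)ethenyl]lithium | COc1ccc(/C=C/[Li])cc1 | intermediate (not isolated)
25 | lithium 3-ethoxy-1-[(E)-2-(4-methoxyphenyl)ethenyl]cyclobut-2-en-1-olate (racemic) | CCOC1=CC(O[Li])(/C=C/c2ccc(OC)cc2)C1 | intermediate (not isolated)
26 | 3-[(E)-2-(4-methoxyphenyl)ethenyl]cyclobut-2-en-1-one | COc1ccc(/C=C/C2=CC(=O)C2)cc1 | intermediate
27 | (4E)-5-(4-methoxyphenyl)-3-methylidenepenta-1,4-dien-1-one | COc1ccc(/C=C/C(=C)C=C=O)cc1 | intermediate (not isolated)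
28 | 2-SC-4-[(3E)-4-(4-methoxyphenyl)buta-1,3-dien-2-yl]-3-{[tri(propan-2-yl)silyl]oxy}cyclobut-2-en-1-one (mixture at ring C4) | O=C1C(=C(O[Si](C(C)C)(C(C)C)C(C)C)C1C(=C)/C=C/c1ccc(OC)cc1)[C@H]([C@H](O[Si](C)(C)C(C)(C)C)c1ccc(OC)cc1)c1cc(OC)c2c(c1)O[C@H](c1ccc(OC)c(OC)c1)[C@H]2c1cc(OC)cc(OC)c1 | intermediate (not isolated)
29 | (3E,6E)-2-SC-7-(4-methoxyphenyl)-5-methylidene-3-{[tri(propan-2-yl)silyl]oxy}hepta-1,3,6-trien-1-one | O=C=C(/C(O[Si](C(C)C)(C(C)C)C(C)C)=C\C(=C)/C=C/c1ccc(OC)cc1)[C@H]([C@H](O[Si](C)(C)C(C)(C)C)c1ccc(OC)cc1)c1cc(OC)c2c(c1)O[C@H](c1ccc(OC)c(OC)c1)[C@H]2c1cc(OC)cc(OC)c1 | intermediate (not isolated)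
30 | 2-SC-5-[(E)-2-(4-methoxyphenyl)ethenyl]-3-{[tri(propan-2-yl)silyl]oxy}cyclohexa-2,4-dien-1-one | O=C1CC(/C=C/c2ccc(OC)cc2)=CC(O[Si](C(C)C)(C(C)C)C(C)C)=C1[C@H]([C@H](O[Si](C)(C)C(C)(C)C)c1ccc(OC)cc1)c1cc(OC)c2c(c1)O[C@H](c1ccc(OC)c(OC)c1)[C@H]2c1cc(OC)cc(OC)c1 | intermediate (not isolated)
31 | 2-SC-5-[(E)-2-(4-methoxyphenyl)ethenyl]-3-{[tri(propan-2-yl)silyl]oxy}phenol | COc1ccc(/C=C/c2cc(O)c(c(O[Si](C(C)C)(C(C)C)C(C)C)c2)[C@H]([C@H](O[Si](C)(C)C(C)(C)C)c2ccc(OC)cc2)c2cc(OC)c3c(c2)O[C@H](c2ccc(OC)c(OC)c2)[C@H]3c2cc(OC)cc(OC)c2)cc1 | intermediate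
32 | 2-[(1R,2S)-1-ArB-2-hydroxy-2-(4-methoxyphenyl)ethyl]-5-[(E)-2-(4-methoxyphenyl)ethenyl]benzene-1,3-diol | COc1ccc(/C=C/c2cc(O)c(c(O)c2)[C@H]([C@H](O)c2ccc(OC)cc2)c2cc(OC)c3c(c2)O[C@H](c2ccc(OC)c(OC)c2)[C@H]3c2cc(OC)cc(OC)c2)cc1 | intermediate
33 | (2R,3R)-3-ArB-2-(4-methoxyphenyl)-6-[(E)-2-(4-methoxyphenyl)ethenyl]-2,3-dihydro-1-benzofuran-4-ol | COc1ccc(/C=C/c2cc(O)c3c(c2)O[C@@H](c2ccc(OC)cc2)[C@@H]3c2cc(OC)c3c(c2)O[C@H](c2ccc(OC)c(OC)c2)[C@H]3c2cc(OC)cc(OC)c2)cc1 | intermediate
34 | 4-[(2S,3S)-3-(3,5-dihydroxyphenyl)-4-hydroxy-6-[(2R,3R)-4-hydroxy-2-(4-hydroxyphenyl)-6-[(E)-2-(4-hydroxyphenyl)ethenyl]-2,3-dihydro-1-benzofuran-3-yl]-2,3-dihydro-1-benzofuran-2-yl]benzene-1,2-diol | Oc1ccc(/C=C/c2cc(O)c3c(c2)O[C@@H](c2ccc(O)cc2)[C@@H]3c2cc(O)c3c(c2)O[C@H](c2ccc(O)c(O)c2)[C@H]3c2cc(O)cc(O)c2)cc1 | target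

## Step count and least certain steps

Total: 18 steps. Longest linear sequence: 15 steps (1–9, 11, 12, 15–18). Steps 10 and 13–14 are side branches.

**Step 15 (key step).** The alkyne carbon that must bond to the ketene carbon carries a doubly branched substituent, so the [2+2] cycloaddition may be slow. The vinylketene is present only at low stationary concentration at 80 °C and could then be lost to dimerisation or to cycloaddition through its styryl diene, while the siloxyalkyne slowly degrades.
Fallback: generate the same ketene at room temperature by 1,4-dehydrochlorination instead of ring opening. It sets out from 20. Commercial (E)-4-(4-methoxyphenyl)but-3-en-2-one is converted by Horner–Wadsworth–Emmons reaction with triethyl phosphonoacetate and NaH into ethyl (2E,4E)-5-(4-methoxyphenyl)-3-methylpenta-2,4-dienoate F1. LiOH gives (2E,4E)-5-(4-methoxyphenyl)-3-methylpenta-2,4-dienoic acid F2, and oxalyl chloride gives (2E,4E)-5-(4-methoxyphenyl)-3-methylpenta-2,4-dienoyl chloride F3. Slow addition of F3 to 20 and Et3N in toluene at 25 °C removes a methyl proton and chloride and forms 27 in the presence of the alkyne. The fallback rejoins the route at 27; brief warming then takes 28 through 29 and 30 to 31.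

**Step 12.** The lithium reagents may enolise the α-aryl ester instead of adding to it, which would epimerise the future C3 or eliminate the β-silyloxy group. The hindered carbonyl may also add too slowly.
Fallback: reach the ynolate by oxidising an acetylide. It sets out from 17. i-Bu2AlH gives (2R,3S)-3-[(tert-butyldimethylsilyl)oxy]-2-ArB-3-(4-methoxyphenyl)propan-1-ol F4. Dess–Martin oxidation gives (2S,3S)-3-[(tert-butyldimethylsilyl)oxy]-2-ArB-3-(4-methoxyphenyl)propanal F5, used crude. Corey–Fuchs olefination (CBr4, PPh3, Zn) gives tert-butyl{[(1S,2S)-4,4-dibromo-2-ArB-1-(4-methoxyphenyl)but-3-en-1-yl]oxy}dimethylsilane F6. n-BuLi (2 equiv) then water gives tert-butyl{[(1S,2S)-2-ArB-1-(4-methoxyphenyl)but-3-yn-1-yl]oxy}dimethylsilane F7. Lithiation of F7 and oxidation with LiOOt-Bu gives 19, where the fallback rejoins the route; silylation as in step 12 gives 20.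

**Step 11.** The carbenoid may be diverted to methoxy C–H bonds, to the tertiary C2'–H of another molecule or to carbene dimers. Facial control with so large an aryl group may also be incomplete, giving the C3 epimer.
Fallback: Evans aldol. It sets out from 13. LiOH gives 2-ArB-acetic acid F8. Pivaloyl chloride activation and lithiated (S)-4-benzyl-1,3-oxazolidin-2-one give (4S)-4-benzyl-3-(2-ArB-acetyl)-1,3-oxazolidin-2-one F9. Bu2BOTf, i-Pr2NEt and 4-methoxybenzaldehyde give the syn aldol (4S)-4-benzyl-3-[(2S,3S)-2-ArB-3-hydroxy-3-(4-methoxyphenyl)propanoyl]-1,3-oxazolidin-2-one F10. TBSOTf and 2,6-lutidine give its silyl ether (4S)-4-benzyl-3-[(2S,3S)-3-[(tert-butyldimethylsilyl)oxy]-2-ArB-3-(4-methoxyphenyl)propanoyl]-1,3-oxazolidin-2-one F11. LiOOH gives (2S,3S)-3-[(tert-butyldimethylsilyl)oxy]-2-ArB-3-(4-methoxyphenyl)propanoic acid F12, and Me3SiCHN2 in MeOH gives 17, where the fallback rejoins the route.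

**Step 5.** Condensation at a carbonyl shielded by two ortho alkoxy groups may stall or divert to the azine, and the insertion of step 6 depends on it.
Fallback: make the hydrazone by exchange on an imine. It sets out from 4. NH2OH·HCl with HCO2Na in HCO2H gives 4-bromo-2-[(3,4-dimethoxyphenyl)methoxy]-6-methoxybenzonitrile F13. Addition of 6 (CuBr cat., THF–toluene, heat) and methanol quench gives the N–H imine 1-{4-bromo-2-[(3,4-dimethoxyphenyl)methoxy]-6-methoxyphenyl}-1-(3,5-dimethoxyphenyl)methanimine F14. Exchange with N2H4·H2O and AcOH, which is far easier than condensation with the ketone, gives 9, where the fallback rejoins the route.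

**Step 18.** Seven ether cleavages under a strong Lewis acid may be incomplete, or may be accompanied by ionisation at C2 or C2' with capture by bromide or loss of the adjacent proton, or by addition of HBr to the stilbene.
Fallback: nucleophilic demethylation under basic conditions, with NaSEt in DMF at 130 °C, running from 33 to 34. It attacks the methyl groups by SN2 and never generates a benzylic cation. It makes no new compound (F0).

## Further compounds

F1 | step 15 | ethyl (2E,4E)-5-(4-methoxyphenyl)-3-methylpenta-2,4-dienoate | CCOC(=O)/C=C(C)/C=C/c1ccc(OC)cc1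
F2 | step 15 | (2E,4E)-5-(4-methoxyphenyl)-3-methylpenta-2,4-dienoic acid | OC(=O)/C=C(C)/C=C/c1ccc(OC)cc1
F3 | step 15 | (2E,4E)-5-(4-methoxyphenyl)-3-methylpenta-2,4-dienoyl chloride | ClC(=O)/C=C(C)/C=C/c1ccc(OC)cc1
F4 | step 12 | (2R,3S)-3-[(tert-butyldimethylsilyl)oxy]-2-ArB-3-(4-methoxyphenyl)propan-1-ol | OC[C@H]([C@H](O[Si](C)(C)C(C)(C)C)c1ccc(OC)cc1)c1cc(OC)c2c(c1)O[C@H](c1ccc(OC)c(OC)c1)[C@H]2c1cc(OC)cc(OC)c1
F5 | step 12 | (2S,3S)-3-[(tert-butyldimethylsilyl)oxy]-2-ArB-3-(4-methoxyphenyl)propanal | O=C[C@H]([C@H](O[Si](C)(C)C(C)(C)C)c1ccc(OC)cc1)c1cc(OC)c2c(c1)O[C@H](c1ccc(OC)c(OC)c1)[C@H]2c1cc(OC)cc(OC)c1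
F6 | step 12 | tert-butyl{[(1S,2S)-4,4-dibromo-2-ArB-1-(4-methoxyphenyl)but-3-en-1-yl]oxy}dimethylsilane | BrC(Br)=C[C@H]([C@H](O[Si](C)(C)C(C)(C)C)c1ccc(OC)cc1)c1cc(OC)c2c(c1)O[C@H](c1ccc(OC)c(OC)c1)[C@H]2c1cc(OC)cc(OC)c1
F7 | step 12 | tert-butyl{[(1S,2S)-2-ArB-1-(4-methoxyphenyl)but-3-yn-1-yl]oxy}dimethylsilane | C#C[C@H]([C@H](O[Si](C)(C)C(C)(C)C)c1ccc(OC)cc1)c1cc(OC)c2c(c1)O[C@H](c1ccc(OC)c(OC)c1)[C@H]2c1cc(OC)cc(OC)c1
F8 | step 11 | 2-ArB-acetic acid | OC(=O)Cc1cc(OC)c2c(c1)O[C@H](c1ccc(OC)c(OC)c1)[C@H]2c1cc(OC)cc(OC)c1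
F9 | step 11 | (4S)-4-benzyl-3-(2-ArB-acetyl)-1,3-oxazolidin-2-one | O=C(Cc1cc(OC)c2c(c1)O[C@H](c1ccc(OC)c(OC)c1)[C@H]2c1cc(OC)cc(OC)c1)N1[C@@H](Cc2ccccc2)COC1=O
F10 | step 11 | (4S)-4-benzyl-3-[(2S,3S)-2-ArB-3-hydroxy-3-(4-methoxyphenyl)propanoyl]-1,3-oxazolidin-2-one | O=C([C@H]([C@H](O)c1ccc(OC)cc1)c1cc(OC)c2c(c1)O[C@H](c1ccc(OC)c(OC)c1)[C@H]2c1cc(OC)cc(OC)c1)N1[C@@H](Cc2ccccc2)COC1=O
F11 | step 11 | (4S)-4-benzyl-3-[(2S,3S)-3-[(tert-butyldimethylsilyl)oxy]-2-ArB-3-(4-methoxyphenyl)propanoyl]-1,3-oxazolidin-2-one | O=C([C@H]([C@H](O[Si](C)(C)C(C)(C)C)c1ccc(OC)cc1)c1cc(OC)c2c(c1)O[C@H](c1ccc(OC)c(OC)c1)[C@H]2c1cc(OC)cc(OC)c1)N1[C@@H](Cc2ccccc2)COC1=O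
F12 | step 11 | (2S,3S)-3-[(tert-butyldimethylsilyl)oxy]-2-ArB-3-(4-methoxyphenyl)propanoic acid | OC(=O)[C@H]([C@H](O[Si](C)(C)C(C)(C)C)c1ccc(OC)cc1)c1cc(OC)c2c(c1)O[C@H](c1ccc(OC)c(OC)c1)[C@H]2c1cc(OC)cc(OC)c1
F13 | step 5 | 4-bromo-2-[(3,4-dimethoxyphenyl)methoxy]-6-methoxybenzonitrile | COc1cc(Br)cc(OCc2ccc(OC)c(OC)c2)c1C#N
F14 | step 5 | 1-{4-bromo-2-[(3,4-dimethoxyphenyl)methoxy]-6-methoxyphenyl}-1-(3,5-dimethoxyphenyl)methanimine | COc1cc(Br)cc(OCc2ccc(OC)c(OC)c2)c1C(=N)c1cc(OC)cc(OC)c1
F0 | step 18 | none | none
A1 | alternative 1 | (2S)-7-bromo-2-(3,4-dimethoxyphenyl)-5-methoxy-2,3-dihydro-4H-chromen-4-one | Brc1cc(OC)c2c(c1)O[C@H](c1ccc(OC)c(OC)c1)CC2=O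
A2 | alternative 1 | methyl (2S,3S)-6-bromo-2-(3,4-dimethoxyphenyl)-4-methoxy-2,3-dihydro-1-benzofuran-3-carboxylate | Brc1cc(OC)c2c(c1)O[C@H](c1ccc(OC)c(OC)c1)[C@H]2C(=O)OC
A3 | alternative 2 | 2-[(1R)-1-{4-[(1S)-1-(3,5-dimethoxyphenyl)-2-(4-hydroxy-3-methoxyphenyl)ethyl]-3,5-dihydroxyphenyl}-2-(4-hydroxyphenyl)ethyl]-5-[(E)-2-(4-methoxyphenyl)ethenyl]benzene-1,3-diol | COc1ccc(/C=C/c2cc(O)c(c(O)c2)[C@H](Cc2ccc(O)cc2)c2cc(O)c(c(O)c2)[C@@H](Cc2ccc(O)c(OC)c2)c2cc(OC)cc(OC)c2)cc1
A4 | alternative 2 | (2R,3R)-3-[(2S,3S)-3-(3,5-dimethoxyphenyl)-4-hydroxy-2-(4-hydroxy-3-methoxyphenyl)-2,3-dihydro-1-benzofuran-6-yl]-2-(4-hydroxyphenyl)-6-[(E)-2-(4-methoxyphenyl)ethenyl]-2,3-dihydro-1-benzofuran-4-ol | COc1ccc(/C=C/c2cc(O)c3c(c2)O[C@@H](c2ccc(O)cc2)[C@@H]3c2cc(O)c3c(c2)O[C@H](c2ccc(O)c(OC)c2)[C@H]3c2cc(OC)cc(OC)c2)cc1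
A5 | alternative 3 | 2-[(3S,4S)-4-(3,4-dimethoxyphenyl)-3-(3,5-dimethoxyphenyl)-4-(ethynyloxy)but-1-yn-1-yl]-4,4,5,5-tetramethyl-1,3,2-dioxaborolane | C#CO[C@H](c1ccc(OC)c(OC)c1)[C@H](C#CB1OC(C)(C)C(C)(C)O1)c1cc(OC)cc(OC)c1
A6 | alternative 3 | (2R,3R)-3-ethynyl-4-methoxy-2-(4-methoxyphenyl)-6-[(E)-2-(4-methoxyphenyl)ethenyl]-2,3-dihydro-1-benzofuran | COc1ccc(/C=C/c2cc(OC)c3c(c2)O[C@@H](c2ccc(OC)cc2)[C@@H]3C#C)cc1
A7 | alternative 3 | 2-[(2S,3S)-2-(3,4-dimethoxyphenyl)-3-(3,5-dimethoxyphenyl)-6-{(2R,3R)-4-methoxy-2-(4-methoxyphenyl)-6-[(E)-2-(4-methoxyphenyl)ethenyl]-2,3-dihydro-1-benzofuran-3-yl}-2,3-dihydro-1-benzofuran-4-yl]-4,4,5,5-tetramethyl-1,3,2-dioxaborolane | COc1ccc(/C=C/c2cc(OC)c3c(c2)O[C@@H](c2ccc(OC)cc2)[C@@H]3c2cc(B4OC(C)(C)C(C)(C)O4)c3c(c2)O[C@H](c2ccc(OC)c(OC)c2)[C@H]3c2cc(OC)cc(OC)c2)cc1
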